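The runs were generated by integration on assumed constants, noise included.

A small charge of starting material, 0.500 M in the south run, and twice that charge in the south-west run, each with 1.50 M of coupling partner, were what I had to reason from.

| flask | starting material | coupling partner | time |
|---|---|---|---|
| south | 0.500 M | 1.50 M |  |
| south-west | 1.00 M | 1.50 M |  |
| north-west | 1.00 M | 0.750 M | 37 min |

- south run (time / min: [target] / M): 1.5: 0.0149; 2.3: 0.0205; 3.7: 0.0371; 5.9: 0.0554; 9.3: 0.0778; 15: 0.1163; 23: 0.1449; 37: 0.1692
- south-west run (time / min: [target] / M): 1.5: 0.0250; 2.3: 0.0377; 3.7: 0.0561; 5.9: 0.0854; 9.3: 0.1287; 15: 0.1749; 23: 0.2239; 37: 0.2673

(scatter of a reading: 0.002 M)

* how the opening rate goes with [starting material] round the charge of the south run: the exponent of the rate at two percent of starting material gone to target (one fixed amount of target, the same in the runs compared)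
* target in the north-west run at 37 min, as a share of the starting material charged

- Overall: starting material + coupling partner -> target.
- Constant volume, constant temperature.
- What is held in complexes is read along with the free species.
- "The second partner" is coupling partner.
- An order is taken over about fifteen percent of the charge, up and down.

The readings gave 1.57 for what I called the run ratio, the target of the south-west run over the target of the south run at one clock reading. It read 1.60 up to 5.9 min and 1.56 from 9.3 min on, so time dropped out: one curve, scaled, and the rates stood in that same ratio. Across the doubling of starting material, that made an order of 0.651.

For the north-west run I built the flask up in steps. First I took the main step alone, at the south-west pace up to 5.9 min, 0.0145 M min⁻¹. I assumed order one in coupling partner, which these runs do not test, so cutting it to 0.750 M left 0.268 M at 37 min. Then I added the falling off: the south-west run reached 0.2673 M, about half of its straight line. The steady run ratio showed the same fraction at both charges of starting material, and I assumed that fraction for the north-west run too, which gave 0.134 M, or 13.4% of the charge. Last came the use of coupling partner, the limiting reagent in the north-west run. My 0.134 M of target stood against 0.750 M of coupling partner charged, and I made no correction for it.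

The forecast gave 0.78 and 17%, both above my numbers, and of the partner it said: “The order in coupling partner was never varied, so I assume about 0.7”.

The flask gave an order of 0.70 and 12.8% in the north-west run at 37 min.

    2 coupling partner ⇌ reagent dimer, settled at all times (2.130 L mol⁻¹)
    starting material + reagent dimer → target + coupling partner (0.08520 L mol⁻¹ min⁻¹)
    2 starting material ⇌ idle substrate dimer, settled at all times (1.990 L mol⁻¹)
    target → decomposed product (0.02460 min⁻¹)

Where the same small amount of target had been made, the south-west run went 1.6 times the rate of the south run, 0.016 M min⁻¹ against 0.010 M min⁻¹. Put to the north-west run, the run ratio at 37 min, south-west over north-west, is 2.09, and across the cut in coupling partner that reads as an exponent of 1.07.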